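**Assumption:** the target SMILES contains no stereocentre and no stereogenic double bond, so the compound is achiral and no enantiomer has to be selected.

## Retrosynthetic overview
- The target comes from the MOM/TES-masked isoflavone by one mild acid unmasking.
- Ring C is the only ring built. It is closed last, by inserting one carbon (DMF-DMA) into a 2-hydroxydeoxybenzoin. Rings A and B are bought as arenes.
- Key disconnection: the Cα–C1' bond of the deoxybenzoin. An enolonium (phenacyl cation equivalent) of phloroacetophenone tripivalate is joined to the free C–H of the electron-rich ring B arene, so two normally nucleophilic carbons are coupled.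
- The ring B arene comes from ortho-lithiation of bis-MOM 4-methoxyresorcinol (isovanillin, Dakin oxidation) between its two OMOM groups. The aryllithium is alkylated with I-CH2CH2-C(CH3)2-OTES, made from 3-methylbutane-1,3-diol.

## Route

Step 1
Reactants: 1 isovanillin (3-hydroxy-4-methoxybenzaldehyde)
Product: 3 4-methoxybenzene-1,3-diol, via aryl formate 2 (not isolated)
Conditions: 30% aq H2O2, H2SO4 (cat.), MeOH, 0 °C → rt
Reagents that add atoms: hydrogen peroxide, OO
Why: In this acid-catalysed Dakin (Baeyer–Villiger type) oxidation the para-methoxy group drives aryl migration from the perhemiacetal to oxygen, and formate 2 is methanolysed in the same pot.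

Step 2
Reactants: 3 4-methoxybenzene-1,3-diol
Product: 4 1-methoxy-2,4-bis(methoxymethoxy)benzene
Conditions: MOMCl, i-Pr2NEt, CH2Cl2, 0 °C → rt
Reagents that add atoms: chloromethyl methyl ether (MOMCl), COCCl
Why: Williamson-type O-alkylation of both phenols with the reactive α-chloro ether installs acetals that keep the ring electron-rich, direct lithiation and leave under mild acid.

Step 3
Reactants: 5 3-methylbutane-1,3-diol
Product: 6 4-iodo-2-methylbutan-2-ol
Conditions: I2, PPh3, imidazole, CH2Cl2, 0 °C
Reagents that add atoms: iodine, II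
Why: The Appel iodination ends in an SN2 displacement of the oxyphosphonium group, so only the primary hydroxyl is exchanged and the tertiary one stays.

Step 4
Reactants: 6 4-iodo-2-methylbutan-2-ol
Product: 7 triethyl[(4-iodo-2-methylbutan-2-yl)oxy]silane
Conditions: TESOTf, 2,6-lutidine, CH2Cl2, 0 °C
Reagents that add atoms: triethylsilyl trifluoromethanesulfonate (TESOTf), CC[Si](CC)(CC)OS(=O)(=O)C(F)(F)F
Why: Silyl triflate O-silylation is fast even at a tertiary alcohol and masks the hydroxyl that would quench the aryllithium in step 5 and trap the enolonium in step 8.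

Step 5
Reactants: 4 1-methoxy-2,4-bis(methoxymethoxy)benzene; 7 triethyl[(4-iodo-2-methylbutan-2-yl)oxy]silane
Product: 9 triethyl({4-[3-methoxy-2,6-bis(methoxymethoxy)phenyl]-2-methylbutan-2-yl}oxy)silane (ring B arene), via aryllithium 8 (not isolated)
Conditions: n-BuLi, THF, 0 °C → rt; then 7, DMPU, −78 °C → rt
Reagents that add atoms: none
Why: Directed ortho-metalation occurs at the carbon flanked by the two chelating OMOM groups (cooperative effect), and the aryllithium is alkylated by the unhindered primary iodide in an SN2 reaction.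

Step 6
Reactants: 10 1-(2,4,6-trihydroxyphenyl)ethan-1-one (phloroacetophenone, dried)
Product: 11 2-acetylbenzene-1,3,5-triyl tris(2,2-dimethylpropanoate)
Conditions: PivCl, Et3N, DMAP (cat.), CH2Cl2, 0 °C → rt
Reagents that add atoms: pivaloyl chloride, CC(C)(C)C(=O)Cl
Why: DMAP-catalysed acylation caps all three phenols with esters that have no α-hydrogen, make ring A electron-poor and make the ortho oxygens non-nucleophilic, as the key step requires.

Step 7
Reactants: 11 2-acetylbenzene-1,3,5-triyl tris(2,2-dimethylpropanoate)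
Product: 12 2-[1-(trimethylsilyloxy)ethenyl]benzene-1,3,5-triyl tris(2,2-dimethylpropanoate)
Conditions: TMSOTf, Et3N, CH2Cl2, 0 °C; pentane, cold NaHCO3 wash, used crude
Reagents that add atoms: trimethylsilyl trifluoromethanesulfonate (TMSOTf), C[Si](C)(C)OS(=O)(=O)C(F)(F)F
Why: Soft enolisation of the methyl ketone gives the only possible silyl enol ether, because the pivalates cannot enolise.

Step 8
Reactants: 12 2-[1-(trimethylsilyloxy)ethenyl]benzene-1,3,5-triyl tris(2,2-dimethylpropanoate) (1.5 equiv); 9 ring B arene (1.0 equiv)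
Product: 14 2-{[5-methoxy-2,4-bis(methoxymethoxy)-3-(3-methyl-3-triethylsilyloxybutyl)phenyl]acetyl}benzene-1,3,5-triyl tris(2,2-dimethylpropanoate) (protected deoxybenzoin), via enolonium species 13 (not isolated)
Conditions: PhI(OAc)2 (1.45 equiv), BF3·OEt2, CH2Cl2, −78 °C, then 12, 10 min; then 9, −78 → −40 °C; cold NaHCO3 quench
Reagents that add atoms: none
Why: Proposed new method: BF3-activated PhI(OAc)2 turns the silyl enol ether into an O-bound trivalent-iodine enolate (enolonium) whose α-carbon is a phenacyl cation equivalent, and the most nucleophilic C–H of 9 (ortho to one OMOM, para to the other) attacks it in a Friedel–Crafts-type displacement of iodobenzene, while all oxidant is consumed before 9 is added and the pivalates keep ring A from competing and the ortho oxygens from closing to a coumaranone; the closest known reaction type is the metal-free α-arylation and allylation of ketone-derived enolonium species with indoles, pyrroles, thiophenes and allylsilanes, extended here to a trialkoxybenzene.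

Step 9
Reactants: 14 protected deoxybenzoin
Product: 17 5,7-dihydroxy-3-[5-methoxy-2,4-bis(methoxymethoxy)-3-(3-methyl-3-triethylsilyloxybutyl)phenyl]-4H-chromen-4-one, via trihydroxy deoxybenzoin 15 (not isolated), via enaminone 16 (not isolated)
Conditions: NaOMe, MeOH–THF, 0 °C → rt (argon), then AcOH, evaporate; DMF-DMA, THF, 60 °C; aq citric acid work-up
Reagents that add atoms: N,N-dimethylformamide dimethyl acetal (DMF-DMA), COC(OC)N(C)C
Why: Zemplén-type transesterification frees the ring A phenols, the acidic methylene condenses with DMF-DMA, and an ortho phenol closes ring C by addition–elimination on the enaminone (deoxybenzoin route to isoflavones), while the masked 2'-oxygen cannot divert to a benzofuran.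

Step 10
Reactants: 17 protected isoflavone
Product: 18 3-[2,4-dihydroxy-3-(3-hydroxy-3-methylbutyl)-5-methoxyphenyl]-5,7-dihydroxy-4H-chromen-4-one (target)
Conditions: 1.5 M HCl, MeOH–H2O (9:1), 25 °C, stopped at full conversion
Reagents that add atoms: none
Why: Specific-acid-catalysed acetal cleavage and desilylation should run about two orders of magnitude faster at 25 °C (estimated from rate data on simple model compounds) than ionisation of the tertiary alcohol, so all masks should fall before dehydration or chroman closure sets in.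

## Compound list
1 | isovanillin (3-hydroxy-4-methoxybenzaldehyde) | COc1ccc(C=O)cc1O | starting material
2 | 3-hydroxy-4-methoxyphenyl formate | COc1ccc(OC=O)cc1O | intermediate
3 | 4-methoxybenzene-1,3-diol | COc1ccc(O)cc1O | intermediate
4 | 1-methoxy-2,4-bis(methoxymethoxy)benzene | COCOc1ccc(OC)c(OCOC)c1 | intermediate
5 | 3-methylbutane-1,3-diol | CC(C)(O)CCO | starting material
6 | 4-iodo-2-methylbutan-2-ol | CC(C)(O)CCI | intermediate
7 | triethyl[(4-iodo-2-methylbutan-2-yl)oxy]silane | CC[Si](CC)(CC)OC(C)(C)CCI | intermediate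
8 | [3-methoxy-2,6-bis(methoxymethoxy)phenyl]lithium | [Li]c1c(OCOC)ccc(OC)c1OCOC | intermediate
9 | triethyl({4-[3-methoxy-2,6-bis(methoxymethoxy)phenyl]-2-methylbutan-2-yl}oxy)silane | COCOc1ccc(OC)c(OCOC)c1CCC(C)(C)O[Si](CC)(CC)CC | intermediate
10 | 1-(2,4,6-trihydroxyphenyl)ethan-1-one | CC(=O)c1c(O)cc(O)cc1O | starting material
11 | 2-acetylbenzene-1,3,5-triyl tris(2,2-dimethylpropanoate) | CC(=O)c1c(OC(=O)C(C)(C)C)cc(OC(=O)C(C)(C)C)cc1OC(=O)C(C)(C)C | intermediate
12 | 2-[1-(trimethylsilyloxy)ethenyl]benzene-1,3,5-triyl tris(2,2-dimethylpropanoate) | C=C(O[Si](C)(C)C)c1c(OC(=O)C(C)(C)C)cc(OC(=O)C(C)(C)C)cc1OC(=O)C(C)(C)C | intermediate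
13 | O-[acetoxy(phenyl)iodanyl] enolate of 11 (enolonium species) | C=C(OI(OC(C)=O)c1ccccc1)c1c(OC(=O)C(C)(C)C)cc(OC(=O)C(C)(C)C)cc1OC(=O)C(C)(C)C | intermediate
14 | 2-{[5-methoxy-2,4-bis(methoxymethoxy)-3-(3-methyl-3-triethylsilyloxybutyl)phenyl]acetyl}benzene-1,3,5-triyl tris(2,2-dimethylpropanoate) | COCOc1c(CC(=O)c2c(OC(=O)C(C)(C)C)cc(OC(=O)C(C)(C)C)cc2OC(=O)C(C)(C)C)cc(OC)c(OCOC)c1CCC(C)(C)O[Si](CC)(CC)CC | intermediate
15 | 2-[5-methoxy-2,4-bis(methoxymethoxy)-3-(3-methyl-3-triethylsilyloxybutyl)phenyl]-1-(2,4,6-trihydroxyphenyl)ethan-1-one | COCOc1c(CC(=O)c2c(O)cc(O)cc2O)cc(OC)c(OCOC)c1CCC(C)(C)O[Si](CC)(CC)CC | intermediate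
16 | 3-(dimethylamino)-2-[5-methoxy-2,4-bis(methoxymethoxy)-3-(3-methyl-3-triethylsilyloxybutyl)phenyl]-1-(2,4,6-trihydroxyphenyl)prop-2-en-1-one (alkene geometry not fixed, lost on ring closure) | COCOc1c(C(=CN(C)C)C(=O)c2c(O)cc(O)cc2O)cc(OC)c(OCOC)c1CCC(C)(C)O[Si](CC)(CC)CC | intermediate
17 | 5,7-dihydroxy-3-[5-methoxy-2,4-bis(methoxymethoxy)-3-(3-methyl-3-triethylsilyloxybutyl)phenyl]-4H-chromen-4-one | COCOc1c(-c2coc3cc(O)cc(O)c3c2=O)cc(OC)c(OCOC)c1CCC(C)(C)O[Si](CC)(CC)CC | intermediate
18 | 3-[2,4-dihydroxy-3-(3-hydroxy-3-methylbutyl)-5-methoxyphenyl]-5,7-dihydroxy-4H-chromen-4-one (achiral) | COc1cc(-c2coc3cc(O)cc(O)c3c2=O)c(O)c(CCC(C)(C)O)c1O | target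

## Step count and risks
Total step count: 10.
Longest linear sequence: 6 steps (steps 1, 2, 5, 8, 9, 10).

The three steps most likely to fail are 8, 10 and 9.

**Step 8.** The risks are α-acetoxylation on warming, oxidation of 9, and loss of TES before the C–C bond forms.
- The fallback keeps the α-keto cation logic but replaces both partners with stable, pre-formed reagents. It sets out from 12 and 9.
- NBS in THF at 0 °C converts 12 into the phenacyl bromide 2-(2-bromoacetyl)benzene-1,3,5-triyl tris(2,2-dimethylpropanoate) F1.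
- NBS in MeCN at 0 °C brominates 9 at the same activated position to give 4-[3-bromo-5-methoxy-2,6-bis(methoxymethoxy)phenyl]-2-methylbutan-2-yl triethylsilyl ether F2.
- n-BuLi at −78 °C gives [5-methoxy-2,4-bis(methoxymethoxy)-3-(3-methyl-3-triethylsilyloxybutyl)phenyl]lithium F3.
- ZnCl2 then gives [5-methoxy-2,4-bis(methoxymethoxy)-3-(3-methyl-3-triethylsilyloxybutyl)phenyl]zinc chloride F4.
- A Negishi-type coupling of F4 with F1 (NiCl2(dme), 4,4'-di-tert-butyl-2,2'-bipyridine, THF, −20 °C) comes back to the route at 14.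

**Step 10.** The risk is ionisation of the tertiary alcohol between two phenols, giving a chroman or an alkene.
- The fallback avoids Brønsted acid by exchanging the acetals for silyl ethers and unmasking with fluoride. It sets out from 17.
- Excess TMSOTf with 2,2'-bipyridyl in CH2Cl2 at 0 °C converts both ArOMOM groups and both free phenols into OTMS groups. This gives 3-[5-methoxy-3-(3-methyl-3-triethylsilyloxybutyl)-2,4-bis(trimethylsilyloxy)phenyl]-5,7-bis(trimethylsilyloxy)-4H-chromen-4-one F5.
- TBAF buffered with AcOH in THF at 0 °C strips all five silyl groups and comes back to the route at 18.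

**Step 9.** The risks are O-methylation of the free 7-hydroxyl by DMF-DMA and air oxidation of the polyphenolate.
- The fallback inserts the carbon before any phenol is freed, so that deacylation itself triggers ring closure. It sets out from 14.
- tert-Butoxybis(dimethylamino)methane in toluene at 90 °C gives 2-{3-(dimethylamino)-2-[5-methoxy-2,4-bis(methoxymethoxy)-3-(3-methyl-3-triethylsilyloxybutyl)phenyl]prop-2-enoyl}benzene-1,3,5-triyl tris(2,2-dimethylpropanoate) F6.
- K2CO3 in MeOH followed by AcOH removes the pivalates and closes ring C, coming back to the route at 17.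

## Further compounds
F1 | step 8 | 2-(2-bromoacetyl)benzene-1,3,5-triyl tris(2,2-dimethylpropanoate) | O=C(CBr)c1c(OC(=O)C(C)(C)C)cc(OC(=O)C(C)(C)C)cc1OC(=O)C(C)(C)C
F2 | step 8 | 4-[3-bromo-5-methoxy-2,6-bis(methoxymethoxy)phenyl]-2-methylbutan-2-yl triethylsilyl ether | COCOc1c(Br)cc(OC)c(OCOC)c1CCC(C)(C)O[Si](CC)(CC)CC
F3 | step 8 | [5-methoxy-2,4-bis(methoxymethoxy)-3-(3-methyl-3-triethylsilyloxybutyl)phenyl]lithium | [Li]c1cc(OC)c(OCOC)c(CCC(C)(C)O[Si](CC)(CC)CC)c1OCOC
F4 | step 8 | [5-methoxy-2,4-bis(methoxymethoxy)-3-(3-methyl-3-triethylsilyloxybutyl)phenyl]zinc chloride | Cl[Zn]c1cc(OC)c(OCOC)c(CCC(C)(C)O[Si](CC)(CC)CC)c1OCOC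
F5 | step 10 | 3-[5-methoxy-3-(3-methyl-3-triethylsilyloxybutyl)-2,4-bis(trimethylsilyloxy)phenyl]-5,7-bis(trimethylsilyloxy)-4H-chromen-4-one | COc1cc(-c2coc3cc(O[Si](C)(C)C)cc(O[Si](C)(C)C)c3c2=O)c(O[Si](C)(C)C)c(CCC(C)(C)O[Si](CC)(CC)CC)c1O[Si](C)(C)C
F6 | step 9 | 2-{3-(dimethylamino)-2-[5-methoxy-2,4-bis(methoxymethoxy)-3-(3-methyl-3-triethylsilyloxybutyl)phenyl]prop-2-enoyl}benzene-1,3,5-triyl tris(2,2-dimethylpropanoate) | COCOc1c(C(=CN(C)C)C(=O)c2c(OC(=O)C(C)(C)C)cc(OC(=O)C(C)(C)C)cc2OC(=O)C(C)(C)C)cc(OC)c(OCOC)c1CCC(C)(C)O[Si](CC)(CC)CC
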